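## Retrosynthetic overview

1. Nortopsentin C ⇒ its N-tosyl derivative on the bromoindole nitrogen; sulfonamide hydrolysis is the last step.
2. The imidazole is the only ring built, and it is built last. Both indoles are bought intact. N1–C5 and N3–C4 form in one operation from 6-bromo-3-ethynyl-1-tosylindole (C4–C5 unit) and indole-3-carboxamidoxime (N–C2–N unit). This is the new step: Au-catalysed O-vinylation, [3,3] shift, cyclodehydration, with the N–O bond as internal oxidant.
3. Alkyne ⇒ 6-bromoindole, by C3 iodination, N-tosylation, C–I-selective Sonogashira coupling and desilylation.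
4. Amidoxime ⇒ indole-3-carbonitrile plus hydroxylamine.

Assumption: the target SMILES has no stereocentre, stereoaxis or stereo descriptor, so the molecule is achiral and "single enantiomer" needs no stereocontrol. The imidazole 1H/3H tautomers count as one compound.

## Route

Step 1
Reactants: 1 6-bromo-1H-indole
Product: 2 6-bromo-3-iodo-1H-indole
Conditions: I2 (1.05 equiv), KOH (2.5 equiv), DMF, rt, 1 h; aq NaHSO3; used at once
Reagents that add atoms: iodine, II
Why: Electrophilic aromatic substitution of the indolyl anion takes place only at the most nucleophilic position C3, and the C6–Br bond is untouched.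

Step 2
Reactants: 2 6-bromo-3-iodo-1H-indole
Product: 3 6-bromo-3-iodo-1-tosyl-1H-indole
Conditions: TsCl (1.2 equiv), 50% aq NaOH, n-Bu4NHSO4 (5 mol %), CH2Cl2, 0 °C to rt
Reagents that add atoms: p-toluenesulfonyl chloride, Cc1ccc(cc1)S(=O)(=O)Cl
Why: Phase-transfer N-sulfonylation of the indolide is fast and clean, and the electron-withdrawing tosyl group stabilises the labile 3-iodoindole and the later 3-ethynylindole.

Step 3
Reactants: 3 6-bromo-3-iodo-1-tosyl-1H-indole; 4 ethynyltrimethylsilane
Product: 5 6-bromo-1-tosyl-3-[(trimethylsilyl)ethynyl]-1H-indole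
Conditions: PdCl2(PPh3)2 (2 mol %), CuI (4 mol %), Et3N, THF, rt, degassed
Reagents that add atoms: none
Why: In this Sonogashira coupling at room temperature, oxidative addition into C3–I is far faster than into C6–Br, so only the iodide is replaced.

Step 4
Reactants: 5 6-bromo-1-tosyl-3-[(trimethylsilyl)ethynyl]-1H-indole
Product: 6 6-bromo-3-ethynyl-1-tosyl-1H-indole
Conditions: K2CO3 (0.2 equiv), MeOH/THF 1:1, 0 °C to rt, 30 min
Reagents that add atoms: none
Why: Methoxide-catalysed protodesilylation of the alkynylsilane is much faster than attack on the N-sulfonyl group under these short, mild conditions.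

Step 5
Reactants: 7 1H-indole-3-carbonitrile
Product: 8 (Z)-N'-hydroxy-1H-indole-3-carboximidamide
Conditions: 50% aq NH2OH (5 equiv), EtOH, 80 °C, 16 h
Reagents that add atoms: hydroxylamine, NO
Why: Nucleophilic addition of hydroxylamine to the nitrile (classical amidoxime synthesis) gives the thermodynamically preferred Z-amidoxime, whose C=N geometry is lost later and has no consequence.

Step 6
Reactants: 6 6-bromo-3-ethynyl-1-tosyl-1H-indole; 8 (Z)-N'-hydroxy-1H-indole-3-carboximidamide
Product: 11 6-bromo-3-[2-(1H-indol-3-yl)-1H-imidazol-4-yl]-1-tosyl-1H-indole, via O-vinyl amidoxime 9 (not isolated), via N-phenacyl-type amidine 10 (not isolated)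
Conditions: IPrAuNTf2 (5 mol %), PivOH (30 mol %), 4 Å MS, 1,4-dioxane, 45 °C, 6 h, then 100 °C, 12 h
Reagents that add atoms: none
Why: Proposed new method: a bulky cationic NHC–gold(I) π-acid activates the terminal alkyne for Markovnikov attack (positive charge at the indolyl-bearing carbon) by the α-effect oxygen of the unprotected amidoxime to give 9, whose imino-hydroxylamine tautomer (PivOH as proton shuttle) undergoes an irreversible [3,3]-sigmatropic shift that breaks the weak N–O bond and forms the CH2–N bond (10), after which the freed amidine =NH condenses with the ketone and loses water to aromatise, so the bromoindolyl carbon becomes C4, the alkyne CH becomes C5 and the amidoxime carbon becomes C2, redox-neutrally, without any reagent able to touch C–Br or N–Ts and without forming a stereocentre; the closest known reaction types are the gold-catalysed O-addition of N-arylhydroxylamines or oximes to alkynes followed by a [3,3] shift (indole and pyrrole syntheses) and the thermal amidoxime/propiolate conjugate addition–[3,3] imidazole synthesis, which so far needs an electron-poor alkyne.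

Step 7
Reactants: 11 6-bromo-3-[2-(1H-indol-3-yl)-1H-imidazol-4-yl]-1-tosyl-1H-indole
Product: 12 nortopsentin C, 6-bromo-3-[2-(1H-indol-3-yl)-1H-imidazol-4-yl]-1H-indole
Conditions: 2 M aq NaOH (5 equiv), 1,4-dioxane, 80 °C, N2
Reagents that add atoms: none
Why: Hydroxide attacks sulfur and expels the stabilised indolide (N-sulfonyl hydrolysis), the alcohol-free medium prevents formation of an alkyl tosylate that could N-alkylate the imidazole, and the aryl bromide is inert.

## Compound list

1 | 6-bromo-1H-indole | Brc1ccc2cc[nH]c2c1 | starting material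
2 | 6-bromo-3-iodo-1H-indole | Brc1ccc2c(I)c[nH]c2c1 | intermediate
3 | 6-bromo-3-iodo-1-tosyl-1H-indole | Cc1ccc(cc1)S(=O)(=O)n1cc(I)c2ccc(Br)cc12 | intermediate
4 | ethynyltrimethylsilane | C#C[Si](C)(C)C | starting material
5 | 6-bromo-1-tosyl-3-[(trimethylsilyl)ethynyl]-1H-indole | Cc1ccc(cc1)S(=O)(=O)n1cc(C#C[Si](C)(C)C)c2ccc(Br)cc12 | intermediate
6 | 6-bromo-3-ethynyl-1-tosyl-1H-indole | Cc1ccc(cc1)S(=O)(=O)n1cc(C#C)c2ccc(Br)cc12 | intermediate
7 | 1H-indole-3-carbonitrile | N#Cc1c[nH]c2ccccc12 | starting material
8 | (Z)-N'-hydroxy-1H-indole-3-carboximidamide | N/C(=N\O)c1c[nH]c2ccccc12 | intermediate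
9 | (Z)-N'-{[1-(6-bromo-1-tosyl-1H-indol-3-yl)ethenyl]oxy}-1H-indole-3-carboximidamide (O-vinyl amidoxime) | C=C(O/N=C(\N)c1c[nH]c2ccccc12)c1cn(S(=O)(=O)c2ccc(C)cc2)c2cc(Br)ccc12 | intermediate
10 | N-[2-(6-bromo-1-tosyl-1H-indol-3-yl)-2-oxoethyl]-1H-indole-3-carboximidamide (N-phenacyl-type amidine) | N=C(NCC(=O)c1cn(S(=O)(=O)c2ccc(C)cc2)c2cc(Br)ccc12)c1c[nH]c2ccccc12 | intermediate
11 | 6-bromo-3-[2-(1H-indol-3-yl)-1H-imidazol-4-yl]-1-tosyl-1H-indole | Cc1ccc(cc1)S(=O)(=O)n1cc(-c2c[nH]c(-c3c[nH]c4ccccc34)n2)c2ccc(Br)cc12 | intermediate
12 | nortopsentin C | Brc1ccc2c(-c3c[nH]c(-c4c[nH]c5ccccc45)n3)c[nH]c2c1 | target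

## Step count and risks

Total step count: 7. Longest linear sequence: 6 (steps 1, 2, 3, 4, 6, 7). Step 5 is the one-step side branch.

**Highest risk: step 6, the proposed new step.**
- The basic amidoxime may bind and deactivate gold.
- N-attack may compete with O-attack.
- Compound 9 may close reversibly to a 5-methyl-4,5-dihydro-1,2,4-oxadiazole.
- The [3,3] shift may need more heat than planned.

The fallback is known chemistry. It sets out from 1 and 8 and comes back at 12, so 11 and step 7 are skipped.
- 1 is acylated at C3 with chloroacetyl chloride and pyridine in dioxane at 60 °C to give 1-(6-bromo-1H-indol-3-yl)-2-chloroethan-1-one F1.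
- 8 is hydrogenolysed (H2, Raney Ni, MeOH/AcOH) to 1H-indole-3-carboximidamide F2.
- F1 and F2 are joined by the classical amidine/α-haloketone imidazole condensation (KHCO3, THF/H2O, reflux). N-alkylation at CH2Cl and then cyclodehydration onto the ketone give the same 2,4-pattern and hence 12.

**Second risk: step 3.**
- Some oxidative addition at C6–Br could lead to double alkynylation.
- Glaser dimerisation of 4 and protodeiodination of 3 are also possible.

The fallback avoids palladium and the iodide entirely. It sets out from 1 and comes back at 6.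
- Vilsmeier–Haack formylation (POCl3, DMF, then aq NaOH) gives 6-bromo-1H-indole-3-carbaldehyde F3.
- N-tosylation (TsCl, Et3N, DMAP, CH2Cl2) gives 6-bromo-1-tosyl-1H-indole-3-carbaldehyde F4.
- Colvin one-carbon homologation with pre-lithiated trimethylsilyldiazomethane (TMSCHN2, LDA, THF, −78 °C to rt) converts the aldehyde directly into alkyne 6.

**Third risk: step 5.**
- The nitrile is a vinylogous cyanamide, deactivated by the indole nitrogen.
- Direct addition of hydroxylamine may therefore be slow and accompanied by the primary amide.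

The fallback activates the nitrile electrophilically instead. It sets out from 7 and comes back at 8.
- Pinner reaction (HCl gas, EtOH/dioxane, 0 °C) gives ethyl 1H-indole-3-carboximidate F5, handled as its hydrochloride.
- Treatment with NH2OH·HCl and Et3N in EtOH at rt exchanges ethoxide for hydroxylamine and gives 8.

## Further compounds

F1 | step 6 | 1-(6-bromo-1H-indol-3-yl)-2-chloroethan-1-one | O=C(CCl)c1c[nH]c2cc(Br)ccc12
F2 | step 6 | 1H-indole-3-carboximidamide | N=C(N)c1c[nH]c2ccccc12
F3 | step 3 | 6-bromo-1H-indole-3-carbaldehyde | O=Cc1c[nH]c2cc(Br)ccc12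
F4 | step 3 | 6-bromo-1-tosyl-1H-indole-3-carbaldehyde | Cc1ccc(cc1)S(=O)(=O)n1cc(C=O)c2ccc(Br)cc12
F5 | step 5 | ethyl 1H-indole-3-carboximidate | CCOC(=N)c1c[nH]c2ccccc12
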